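**Plan**

- Retrosynthesis: after desilylation, the benzylic C7' carbon is taken back to a γ-lactone carbonyl plus the ring A aryllithium. The oxolane is then cut at O1–C2 and C5–C4, leaving formaldehyde and a lactone-fused aryl cyclopropane. The cyclopropane goes back to an enal and a bromomalonate, the enal to an aryl iodide (Heck), and the side chain is cut at C7''–C8'' (aldol) and O–C8'' (phenol alkylation).
- Feature used: C2 of the oxolane is benzylic to ring B, which has a para ether oxygen (latent cation). C4 carries C7', which can stand at the carboxyl level (latent enolate). The C3 CH2OH and C4 CH2Ar groups are cis, so C2–C3–C4 can be a donor–acceptor cyclopropane whose C3/C4 substituents are tied as a γ-lactone; O1–C5H2 is then one molecule of formaldehyde.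
- Forward order: side chain on an iodoarene → enal → cyclopropane → γ-lactone (temporary ring) → oxolane by formal [3+2] → loss of the activating ester → lactone opened by aryllithium → hydrogenolysis → desilylation.
- Stereochemistry: C7''/C8'' from the (R)-4-benzyloxazolidinone syn-aldol; C3 from the amine-catalysed cyclopropanation; C4 from the cis ring fusion forced by the lactone; C2 by equilibration to the convex face during the annulation.

Key step: step 10

Remarks: Oxolane locants follow the target (O1, C2 aryl, C3 CH2OH = C9, C4 benzyl with benzylic carbon C7', C5); C7''–C9'' are the glycerol carbons; rings A, B, C are the benzyl arene, the C2 arene and the carbinol arene. SC = (1S,2S)-1,3-bis(tert-butyldimethylsilyloxy)-1-[3-methoxy-4-(triisopropylsilyloxy)phenyl]propan-2-yl; ArB = 3-methoxy-4-(SC-oxy)phenyl. Paraformaldehyde is the source of 20. Hemiketal 26 is taken as a mixture at the hemiketal carbon, which is removed in step 13.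

**Step 1**
Reactants: 1 vanillin; 2 chlorotriisopropylsilane
Product: 3 3-methoxy-4-(triisopropylsilyloxy)benzaldehyde
Conditions: imidazole, DMF, rt
Reagents that add atoms: chlorotriisopropylsilane, CC(C)[Si](Cl)(C(C)C)C(C)C
Why: Imidazole-promoted O-silylation of the phenol; the bulky aryl silyl ether is chosen to outlast the base, hydride, Lewis acid and hydrogenation steps that follow.

**Step 2**
Reactants: 4 4-iodo-2-methoxyphenol; 5 (4R)-4-benzyl-3-(chloroacetyl)-1,3-oxazolidin-2-one
Product: 6 (4R)-4-benzyl-3-[(4-iodo-2-methoxyphenoxy)acetyl]-1,3-oxazolidin-2-one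
Conditions: K2CO3, NaI (cat.), acetone, rt
Reagents that add atoms: (4R)-4-benzyl-3-(chloroacetyl)-1,3-oxazolidin-2-one, O=C(CCl)N1[C@H](Cc2ccccc2)COC1=O
Why: Williamson-type SN2 alkylation of the phenoxide at the activated α-chloro imide (iodide-assisted), under a base too weak to cleave the imide at room temperature.

**Step 3**
Reactants: 6; 3
Product: 8 (4R)-4-benzyl-3-{(2R,3S)-3-hydroxy-2-(4-iodo-2-methoxyphenoxy)-3-[3-methoxy-4-(triisopropylsilyloxy)phenyl]propanoyl}-1,3-oxazolidin-2-one, via dibutylboron Z-enolate 7 (not isolated)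
Conditions: n-Bu2BOTf, i-Pr2NEt, CH2Cl2, −78 to 0 °C; 3, −78 to 0 °C; then pH 7 buffer, MeOH, 30% H2O2, 0 °C
Reagents that add atoms: 3-methoxy-4-(triisopropylsilyloxy)benzaldehyde, COc1cc(C=O)ccc1O[Si](C(C)C)(C(C)C)C(C)C
Why: Evans syn-aldol: soft enolisation gives the (Z)-boron enolate, which reacts through a closed chair transition state on the face away from the benzyl group of the (R)-auxiliary, so C8'' and C7'' are set as the syn (threo) pair that becomes 7''S,8''S in the triol.

**Step 4**
Reactants: 8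
Product: 9 (1S,2S)-2-(4-iodo-2-methoxyphenoxy)-1-[3-methoxy-4-(triisopropylsilyloxy)phenyl]propane-1,3-diol
Conditions: LiBH4, THF, MeOH (1 equiv), 0 °C
Reagents that add atoms: none
Why: Reductive cleavage of the N-acyl oxazolidinone (hydride attack at the exocyclic carbonyl) gives the primary alcohol without touching the two new stereocentres, the aryl iodide or the aryl silyl ether.

**Step 5**
Reactants: 9; 10 tert-butyldimethylsilyl triflate
Product: 11 (1S,2S)-1,3-bis(tert-butyldimethylsilyloxy)-2-(4-iodo-2-methoxyphenoxy)-1-[3-methoxy-4-(triisopropylsilyloxy)phenyl]propane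
Conditions: 2,6-lutidine, CH2Cl2, 0 °C
Reagents that add atoms: tert-butyldimethylsilyl triflate, CC(C)(C)[Si](C)(C)OS(=O)(=O)C(F)(F)F
Why: Silylation of the secondary benzylic and the primary hydroxyl group with a silyl triflate and a hindered base; the silyl ethers are all removed together at the end.

**Step 6**
Reactants: 11; 12 acrolein
Product: 13 (E)-3-ArB-prop-2-enal
Conditions: Pd(OAc)2 (5 mol%), NaHCO3, n-Bu4NCl, DMF, 50 °C
Reagents that add atoms: acrolein, C=CC=O
Why: Mizoroki–Heck reaction under ligand-free phase-transfer conditions: oxidative addition of the aryl iodide, insertion of acrolein at its unsubstituted terminus and syn β-hydride elimination should give the (E)-enal.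

**Step 7**
Reactants: 14 dibenzyl malonate; 15 N-bromosuccinimide
Product: 16 dibenzyl 2-bromomalonate
Conditions: NBS (1.0 equiv), Mg(ClO4)2 (10 mol%), MeCN, rt
Reagents that add atoms: N-bromosuccinimide, O=C1CCC(=O)N1Br
Why: Electrophilic α-bromination of the Lewis-acid-activated malonate enol, held at the monobromide by the stoichiometry.

**Step 8**
Reactants: 13; 16
Product: 17 dibenzyl (2R,3S)-3-ArB-2-formylcyclopropane-1,1-dicarboxylate
Conditions: (S)-2-[diphenyl(trimethylsilyloxy)methyl]pyrrolidine (20 mol%), 2,6-lutidine (1.2 equiv), CH2Cl2, 0 °C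
Reagents that add atoms: dibenzyl 2-bromomalonate, O=C(OCc1ccccc1)C(Br)C(=O)OCc1ccccc1
Why: Michael-initiated ring closure under iminium–enamine catalysis: the bromomalonate anion adds to the β-carbon of the (E)-iminium ion on the face left open by the diphenyl(silyloxy)methyl group of the (S)-catalyst (aryl-bearing carbon 3S), and the enamine then displaces bromide to give the trans formyl cyclopropane (2R); a facial error would give a separable diastereomer because the side chain is already enantiopure.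

**Step 9**
Reactants: 17
Product: 19 benzyl (1R,5R,6S)-6-ArB-2-oxo-3-oxabicyclo[3.1.0]hexane-1-carboxylate, via hydroxymethyl cyclopropane diester 18 (not isolated)
Conditions: NaBH4, THF–i-PrOH, 0 °C to rt
Reagents that add atoms: none
Why: Chemoselective borohydride reduction of the aldehyde; the alkoxide is cis to one of the geminal esters and lactonises (5-exo-trig acyl substitution), which differentiates the two esters and builds the temporary ring.

**Step 10**
Reactants: 19; 20 formaldehyde (charged as paraformaldehyde)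
Product: 21 benzyl (1S,5R,6S)-6-ArB-2-oxo-3,7-dioxabicyclo[3.3.0]octane-1-carboxylate
Conditions: Sn(OTf)2 (10 mol%), (CH2O)n (5 equiv), 2,6-di-tert-butyl-4-methylpyridine (20 mol%), 4 Å MS, CH2Cl2, rt
Reagents that add atoms: formaldehyde, C=O
Why: Sn(OTf)2 binds the lactone and ester carbonyls on C1 of 19 and the C1–C6 bond, pushed by the para-alkoxy arene on C6, opens to a benzylic cation paired with the stabilised enolate; the oxygen of formaldehyde adds to the benzylic carbon and the enolate carbon then closes on the O-alkyl oxocarbenium carbon, so O1–C2 and C5–C4 of the oxolane arise in one operation. The closest known reaction type is the Lewis acid catalysed formal [3+2] annulation of 2-arylcyclopropane-1,1-dicarboxylates with aldehydes to oxolanes. The new five-membered ring closes by an aldol-type C–C bond formation that is formally 5-(enolexo)-endo-trig on the unhindered O=CH2 unit, or, seen as a whole, by an asynchronous [3+2] process. The quaternary C4 (C1 of 21) is controlled by the lactone tether, which allows only a cis ring fusion and so relays the configuration of C3 (C5), a centre the reaction does not touch. The benzylic C2 (C6) is controlled thermodynamically: ionisation at this carbon is reversible in the cyclopropane, in the ion pair and in the product, so the aryl group should settle on the convex face, trans to C9, whichever epimer forms first. The step needs cleavage of C1–C6 and not C1–C5, capture by formaldehyde before proton loss or oligomerisation, and survival of the silyl ethers: the donor arene secures the first, the excess of cracked paraformaldehyde the second, and the mild catalyst with a hindered pyridine as acid scavenger the third.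

**Step 11**
Reactants: 21
Product: 23 (1R,5R,6S)-6-ArB-3,7-dioxabicyclo[3.3.0]octan-2-one, via angular carboxylic acid 22 (not isolated)
Conditions: H2 (1 atm), Pd/C, EtOAc, rt, short; filter; toluene, 90 °C
Reagents that add atoms: none
Why: Hydrogenolysis of the benzyl ester, much faster than cleavage of the non-phenolic benzylic ethers, gives the malonic half acid, which loses CO2 on warming through the lactone enol; reprotonation can only give the cis-fused lactone, so C4 ends with C7' cis to C9.

**Step 12**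
Reactants: 23; 24 1-(benzyloxy)-4-bromo-2-methoxybenzene
Product: 26 (1R,5R,6S)-6-ArB-2-[4-(benzyloxy)-3-methoxyphenyl]-3,7-dioxabicyclo[3.3.0]octan-2-ol, via aryllithium 25 (not isolated)
Conditions: 24, n-BuLi, THF, −78 °C; then 23, −78 °C; NH4Cl (aq)
Reagents that add atoms: 1-(benzyloxy)-4-bromo-2-methoxybenzene (as its aryllithium), COc1cc(Br)ccc1OCc1ccccc1
Why: Bromine–lithium exchange and addition of the aryllithium to the γ-lactone at −78 °C, where the lithium hemiketal alkoxide does not collapse, so only one aryl group is added; no stereocentre of consequence is formed.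

**Step 13**
Reactants: 26
Product: 27 4-{[(3R,4R,5S)-5-ArB-4-(hydroxymethyl)oxolan-3-yl]methyl}-2-methoxyphenol
Conditions: H2 (3 atm), Pd/C, EtOAc–EtOH, rt
Reagents that add atoms: none
Why: Hydrogenolysis first frees the ring A phenol, and the hemiketal (through its open hydroxy ketone or by direct cleavage of its benzylic C–O bonds) should then be reduced to CH2, because a para-hydroxybenzylic C–O bond is cleaved far more readily than the benzylic ethers on rings B and C, whose para oxygens are alkylated or silylated; C4 is not touched under neutral conditions.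

**Step 14**
Reactants: 27
Product: 28 (1S,2S)-1-(4-hydroxy-3-methoxyphenyl)-2-{4-[(2S,3R,4R)-4-[(4-hydroxy-3-methoxyphenyl)methyl]-3-(hydroxymethyl)oxolan-2-yl]-2-methoxyphenoxy}propane-1,3-diol
Conditions: TBAF, AcOH (1:1), THF, 0 °C to rt
Reagents that add atoms: none
Why: Fluoride cleaves the aryl triisopropylsilyl ether and the two tert-butyldimethylsilyl ethers, while acetic acid keeps the phenols protonated so that no quinone methide can form at C7''.

**Compound list**

1 | vanillin | COc1cc(C=O)ccc1O | starting material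
2 | chlorotriisopropylsilane | CC(C)[Si](Cl)(C(C)C)C(C)C | starting material
3 | 3-methoxy-4-(triisopropylsilyloxy)benzaldehyde | COc1cc(C=O)ccc1O[Si](C(C)C)(C(C)C)C(C)C | intermediate
4 | 4-iodo-2-methoxyphenol | COc1cc(I)ccc1O | starting material
5 | (4R)-4-benzyl-3-(chloroacetyl)-1,3-oxazolidin-2-one | O=C(CCl)N1[C@H](Cc2ccccc2)COC1=O | starting material
6 | (4R)-4-benzyl-3-[(4-iodo-2-methoxyphenoxy)acetyl]-1,3-oxazolidin-2-one | COc1cc(I)ccc1OCC(=O)N1[C@H](Cc2ccccc2)COC1=O | intermediate
7 | dibutylboron (Z)-enolate of 6 (aryloxy and boryloxy groups cis) | COc1cc(I)ccc1O/C=C(\OB(CCCC)CCCC)N1[C@H](Cc2ccccc2)COC1=O | intermediate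
8 | (4R)-4-benzyl-3-{(2R,3S)-3-hydroxy-2-(4-iodo-2-methoxyphenoxy)-3-[3-methoxy-4-(triisopropylsilyloxy)phenyl]propanoyl}-1,3-oxazolidin-2-one (syn aldol) | COc1cc(I)ccc1O[C@@H](C(=O)N1[C@H](Cc2ccccc2)COC1=O)[C@@H](O)c1ccc(O[Si](C(C)C)(C(C)C)C(C)C)c(OC)c1 | intermediate
9 | (1S,2S)-2-(4-iodo-2-methoxyphenoxy)-1-[3-methoxy-4-(triisopropylsilyloxy)phenyl]propane-1,3-diol | COc1cc(I)ccc1O[C@@H](CO)[C@@H](O)c1ccc(O[Si](C(C)C)(C(C)C)C(C)C)c(OC)c1 | intermediate
10 | tert-butyldimethylsilyl triflate | CC(C)(C)[Si](C)(C)OS(=O)(=O)C(F)(F)F | starting material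
11 | (1S,2S)-1,3-bis(tert-butyldimethylsilyloxy)-2-(4-iodo-2-methoxyphenoxy)-1-[3-methoxy-4-(triisopropylsilyloxy)phenyl]propane | COc1cc(I)ccc1O[C@@H](CO[Si](C)(C)C(C)(C)C)[C@@H](O[Si](C)(C)C(C)(C)C)c1ccc(O[Si](C(C)C)(C(C)C)C(C)C)c(OC)c1 | intermediate
12 | acrolein | C=CC=O | starting material
13 | (E)-3-ArB-prop-2-enal | COc1cc(/C=C/C=O)ccc1O[C@@H](CO[Si](C)(C)C(C)(C)C)[C@@H](O[Si](C)(C)C(C)(C)C)c1ccc(O[Si](C(C)C)(C(C)C)C(C)C)c(OC)c1 | intermediate
14 | dibenzyl malonate | O=C(CC(=O)OCc1ccccc1)OCc1ccccc1 | starting material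
15 | N-bromosuccinimide | O=C1CCC(=O)N1Br | starting material
16 | dibenzyl 2-bromomalonate | O=C(OCc1ccccc1)C(Br)C(=O)OCc1ccccc1 | intermediate
17 | dibenzyl (2R,3S)-3-ArB-2-formylcyclopropane-1,1-dicarboxylate (aryl and formyl trans) | COc1cc([C@@H]2[C@@H](C=O)C2(C(=O)OCc3ccccc3)C(=O)OCc3ccccc3)ccc1O[C@@H](CO[Si](C)(C)C(C)(C)C)[C@@H](O[Si](C)(C)C(C)(C)C)c1ccc(O[Si](C(C)C)(C(C)C)C(C)C)c(OC)c1 | intermediate
18 | dibenzyl (2R,3S)-3-ArB-2-(hydroxymethyl)cyclopropane-1,1-dicarboxylate | COc1cc([C@@H]2[C@@H](CO)C2(C(=O)OCc3ccccc3)C(=O)OCc3ccccc3)ccc1O[C@@H](CO[Si](C)(C)C(C)(C)C)[C@@H](O[Si](C)(C)C(C)(C)C)c1ccc(O[Si](C(C)C)(C(C)C)C(C)C)c(OC)c1 | intermediate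
19 | benzyl (1R,5R,6S)-6-ArB-2-oxo-3-oxabicyclo[3.1.0]hexane-1-carboxylate (aryl exo, trans to the lactone CH2) | COc1cc([C@@H]2[C@H]3COC(=O)[C@@]23C(=O)OCc4ccccc4)ccc1O[C@@H](CO[Si](C)(C)C(C)(C)C)[C@@H](O[Si](C)(C)C(C)(C)C)c1ccc(O[Si](C(C)C)(C(C)C)C(C)C)c(OC)c1 | intermediate
20 | formaldehyde | C=O | starting material
21 | benzyl (1S,5R,6S)-6-ArB-2-oxo-3,7-dioxabicyclo[3.3.0]octane-1-carboxylate (cis-fused, aryl exo) | O=C1[C@@]2(C(=O)OCc5ccccc5)CO[C@H](c3ccc(O[C@@H](CO[Si](C)(C)C(C)(C)C)[C@@H](O[Si](C)(C)C(C)(C)C)c4ccc(O[Si](C(C)C)(C(C)C)C(C)C)c(OC)c4)c(OC)c3)[C@H]2CO1 | intermediate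
22 | (1R,5R,6S)-6-ArB-2-oxo-3,7-dioxabicyclo[3.3.0]octane-1-carboxylic acid | O=C1[C@@]2(C(=O)O)CO[C@H](c3ccc(O[C@@H](CO[Si](C)(C)C(C)(C)C)[C@@H](O[Si](C)(C)C(C)(C)C)c4ccc(O[Si](C(C)C)(C(C)C)C(C)C)c(OC)c4)c(OC)c3)[C@H]2CO1 | intermediate
23 | (1R,5R,6S)-6-ArB-3,7-dioxabicyclo[3.3.0]octan-2-one (cis-fused, aryl exo) | O=C1[C@H]2CO[C@H](c3ccc(O[C@@H](CO[Si](C)(C)C(C)(C)C)[C@@H](O[Si](C)(C)C(C)(C)C)c4ccc(O[Si](C(C)C)(C(C)C)C(C)C)c(OC)c4)c(OC)c3)[C@H]2CO1 | intermediate
24 | 1-(benzyloxy)-4-bromo-2-methoxybenzene | COc1cc(Br)ccc1OCc1ccccc1 | starting material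
25 | [4-(benzyloxy)-3-methoxyphenyl]lithium | [Li]c1ccc(OCc2ccccc2)c(OC)c1 | intermediate
26 | (1R,5R,6S)-6-ArB-2-[4-(benzyloxy)-3-methoxyphenyl]-3,7-dioxabicyclo[3.3.0]octan-2-ol (hemiketal, mixture at C2 of the bicycle) | OC1(c5ccc(OCc6ccccc6)c(OC)c5)[C@H]2CO[C@H](c3ccc(O[C@@H](CO[Si](C)(C)C(C)(C)C)[C@@H](O[Si](C)(C)C(C)(C)C)c4ccc(O[Si](C(C)C)(C(C)C)C(C)C)c(OC)c4)c(OC)c3)[C@H]2CO1 | intermediate
27 | 4-{[(3R,4R,5S)-5-ArB-4-(hydroxymethyl)oxolan-3-yl]methyl}-2-methoxyphenol | COc1cc(C[C@H]2CO[C@H](c3ccc(O[C@@H](CO[Si](C)(C)C(C)(C)C)[C@@H](O[Si](C)(C)C(C)(C)C)c4ccc(O[Si](C(C)C)(C(C)C)C(C)C)c(OC)c4)c(OC)c3)[C@H]2CO)ccc1O | intermediate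
28 | (1S,2S)-1-(4-hydroxy-3-methoxyphenyl)-2-{4-[(2S,3R,4R)-4-[(4-hydroxy-3-methoxyphenyl)methyl]-3-(hydroxymethyl)oxolan-2-yl]-2-methoxyphenoxy}propane-1,3-diol | COc1cc(C[C@H]2CO[C@H](c3ccc(O[C@@H](CO)[C@@H](O)c4ccc(O)c(OC)c4)c(OC)c3)[C@H]2CO)ccc1O | target

**Count**

Total: 14 steps. Longest linear sequence: 12 steps (steps 2–6 and 8–14).

**Steps most likely to fail**

Step 10. The ring-opened ion pair may lose a proton or attack another arene instead of being intercepted by formaldehyde, acid released from the catalyst may strip silyl ethers or ionise C7'', and equilibration at C2 may stop short of the exo isomer. The fallback sets out from 19 and returns at 21, making the two bonds in separate operations. Cyclopropane 19 is opened at the benzylic carbon with water (Yb(OTf)3 cat., wet MeCN) to the hydroxy lactone ester F1. Its benzylic hydroxyl is converted with MOMCl and i-Pr2NEt into the methoxymethyl ether F2, which already holds the O1–C5 unit. TMSOTf with i-Pr2NEt at −78 °C then forms the silyl ketene acetal of the α-benzyloxycarbonyl lactone and ionises the acetal. The tethered oxocarbenium ion closes onto C4 in an intramolecular Mukaiyama-type alkylation, which again can only give the cis-fused 21. The benzylic centre should equilibrate to exo under the same Lewis acid or with a trace of acid afterwards.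

Step 13. Hydrogenolysis may stall at the benzylic alcohol or cyclic ether stage, or go on to cleave the oxolane C2–O1 bond or the C7''–O bond, and the open hydroxy ketone may epimerise at C4. The fallback sets out from 26 and returns at 27, using a carbonyl-specific deoxygenation. The open hydroxy ketone form of 26 is condensed with tosylhydrazine (MeOH, 50 °C) to the tosylhydrazone F3. Reduction with catecholborane and then NaOAc·3H2O at reflux gives the deoxygenated ring A benzyl ether F4. A brief hydrogenolysis (H2 1 atm, Pd/C, EtOAc) then removes only the aryl benzyl ether and gives 27.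

Step 8. The bulky, electron-rich enal may form its iminium ion slowly, so that background addition and amine-induced opening of the very activated cyclopropane lower yield and facial selectivity. The fallback sets out from 13 and returns at 19, bypassing step 9 by a metal carbene route. Enal 13 is reduced (NaBH4, CeCl3·7H2O, MeOH) to the (E)-cinnamyl alcohol F5. Esterification with mono-benzyl malonate (DCC, DMAP) gives the mixed malonate F6, and diazo transfer (4-acetamidobenzenesulfonyl azide, Et3N) gives the diazomalonate F7. Intramolecular cyclopropanation with Rh2(S-PTTL)4 or its enantiomer, whichever delivers the (5R,6S) series, then gives 19 directly, the (E)-alkene placing the aryl group exo. Enantioselectivity of this type of cyclisation is less secure, but the wrong isomer is a diastereomer and should be separable.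

**Further compounds**

F1 | step 10 | benzyl (4R)-4-[ArB(hydroxy)methyl]-2-oxooxolane-3-carboxylate (mixture at the carbinol and at C3 of the lactone) | O=C1OC[C@H](C(O)c3ccc(O[C@@H](CO[Si](C)(C)C(C)(C)C)[C@@H](O[Si](C)(C)C(C)(C)C)c4ccc(O[Si](C(C)C)(C(C)C)C(C)C)c(OC)c4)c(OC)c3)C1C(=O)OCc5ccccc5
F2 | step 10 | benzyl (4R)-4-[ArB(methoxymethoxy)methyl]-2-oxooxolane-3-carboxylate | O=C1OC[C@H](C(OCOC)c3ccc(O[C@@H](CO[Si](C)(C)C(C)(C)C)[C@@H](O[Si](C)(C)C(C)(C)C)c4ccc(O[Si](C(C)C)(C(C)C)C(C)C)c(OC)c4)c(OC)c3)C1C(=O)OCc5ccccc5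
F3 | step 13 | tosylhydrazone of [(3R,4R,5S)-5-ArB-4-(hydroxymethyl)oxolan-3-yl][4-(benzyloxy)-3-methoxyphenyl]methanone | Cc1ccc(cc1)S(=O)(=O)NN=C(c5ccc(OCc6ccccc6)c(OC)c5)[C@H]2CO[C@H](c3ccc(O[C@@H](CO[Si](C)(C)C(C)(C)C)[C@@H](O[Si](C)(C)C(C)(C)C)c4ccc(O[Si](C(C)C)(C(C)C)C(C)C)c(OC)c4)c(OC)c3)[C@H]2CO
F4 | step 13 | [(2S,3R,4R)-2-ArB-4-{[4-(benzyloxy)-3-methoxyphenyl]methyl}oxolan-3-yl]methanol | COc1cc(C[C@H]2CO[C@H](c3ccc(O[C@@H](CO[Si](C)(C)C(C)(C)C)[C@@H](O[Si](C)(C)C(C)(C)C)c4ccc(O[Si](C(C)C)(C(C)C)C(C)C)c(OC)c4)c(OC)c3)[C@H]2CO)ccc1OCc1ccccc1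
F5 | step 8 | (E)-3-ArB-prop-2-en-1-ol | COc1cc(/C=C/CO)ccc1O[C@@H](CO[Si](C)(C)C(C)(C)C)[C@@H](O[Si](C)(C)C(C)(C)C)c1ccc(O[Si](C(C)C)(C(C)C)C(C)C)c(OC)c1
F6 | step 8 | benzyl (E)-3-ArB-prop-2-enyl malonate | COc1cc(/C=C/COC(=O)CC(=O)OCc2ccccc2)ccc1O[C@@H](CO[Si](C)(C)C(C)(C)C)[C@@H](O[Si](C)(C)C(C)(C)C)c1ccc(O[Si](C(C)C)(C(C)C)C(C)C)c(OC)c1
F7 | step 8 | benzyl (E)-3-ArB-prop-2-enyl 2-diazomalonate | COc1cc(/C=C/COC(=O)C(=[N+]=[N-])C(=O)OCc2ccccc2)ccc1O[C@@H](CO[Si](C)(C)C(C)(C)C)[C@@H](O[Si](C)(C)C(C)(C)C)c1ccc(O[Si](C(C)C)(C(C)C)C(C)C)c(OC)c1
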